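**Retrosynthetic overview** (compounds are numbered in the forward route below)
- Target ⇒ its tris-silyl ether ⇒ cut at the exocyclic (Z)-C=C: (S)-β-(arylmethyl)-γ-butyrolactone + silylated 5-hydroxyvanillin (one-flask phosphorylation / Z-selective Horner–Wadsworth–Emmons).
- (S)-Lactone ⇒ prochiral 3-(arylmethyl)cyclobutanone: the ring C5–O1 bond is made by a desymmetrising Baeyer–Villiger oxygen insertion, which sets the only stereocentre (C4).
- Cyclobutanone ⇒ O-silyl eugenol + dichloroketene ([2+2], then dechlorination).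
- Ring order: cyclobutanone first, then ring expansion to the γ-lactone; both benzene rings are bought (eugenol, 5-hydroxyvanillin).

Assumption: in step 4 the ligand enantiomer is the one that delivers the (S)-lactone (its antipode gives R); I have not assigned which ligand enantiomer this is, so it is confirmed by chiral HPLC and optical rotation.

**Step 1**
Reactants: 1 eugenol (4-allyl-2-methoxyphenol)
Product: 2 tert-butyl(4-allyl-2-methoxyphenoxy)dimethylsilane
Conditions: TBSCl, imidazole, DMF, rt
Reagents that add atoms: tert-butyldimethylsilyl chloride, CC(C)(C)[Si](C)(C)Cl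
Why: Imidazole-promoted O-silylation of the phenol gives an aryl silyl ether that tolerates the ketene, zinc, peracid and amide-base steps and is removed by fluoride at the end (phenol protection, no stereocentre).

**Step 2**
Reactants: 2 tert-butyl(4-allyl-2-methoxyphenoxy)dimethylsilane
Product: 3 rac-2,2-dichloro-3-{[4-(tert-butyldimethylsilyloxy)-3-methoxyphenyl]methyl}cyclobutan-1-one
Conditions: Cl3CCOCl, Zn–Cu, Et2O/DME, rt → 35 °C
Reagents that add atoms: trichloroacetyl chloride, ClC(Cl)(Cl)C(Cl)=O
Why: Dichloroketene made in situ undergoes a thermal [2+2] ketene–alkene cycloaddition in which the ketene carbonyl carbon bonds to the terminal CH2, so only the 2,2-dichloro-3-substituted cyclobutanone forms (racemic, and the next step removes the chirality).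

**Step 3**
Reactants: 3 rac-2,2-dichloro-3-{[4-(tert-butyldimethylsilyloxy)-3-methoxyphenyl]methyl}cyclobutan-1-one
Product: 4 3-{[4-(tert-butyldimethylsilyloxy)-3-methoxyphenyl]methyl}cyclobutan-1-one
Conditions: Zn dust, AcOH, rt
Reagents that add atoms: none
Why: Zinc reduces both α-C–Cl bonds through zinc enolates that acetic acid protonates (reductive α-dehalogenation), leaving the achiral cyclobutanone whose two α-CH2 groups are enantiotopic.

**Step 4**
Reactants: 4 3-{[4-(tert-butyldimethylsilyloxy)-3-methoxyphenyl]methyl}cyclobutan-1-one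
Product: 5 (4S)-4-{[4-(tert-butyldimethylsilyloxy)-3-methoxyphenyl]methyl}oxolan-2-one
Conditions: Sc(OTf)3 (5 mol %), chiral N,N′-dioxide ligand (enantiomer giving S), m-CPBA, EtOAc, −20 °C
Reagents that add atoms: m-chloroperbenzoic acid, O=C(OO)c1cccc(Cl)c1
Why: Catalytic asymmetric Baeyer–Villiger oxidation in which the chiral Sc(III) complex holds the Criegee adduct so that only one of the two enantiotopic CH2–C(=O) bonds is antiperiplanar to the O–O bond and migrates, so forming the C5–O1 bond desymmetrises the ring and fixes C4 as S.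

**Step 5**
Reactants: 6 5-hydroxyvanillin (3,4-dihydroxy-5-methoxybenzaldehyde)
Product: 7 3,4-bis(tert-butyldimethylsilyloxy)-5-methoxybenzaldehyde
Conditions: TBSCl (2.5 equiv), imidazole, DMF, rt
Reagents that add atoms: tert-butyldimethylsilyl chloride, CC(C)(C)[Si](C)(C)Cl
Why: Exhaustive O-silylation masks the catechol, which would otherwise quench the phosphonate anion and deactivate the aldehyde as its phenoxide in step 6.

**Step 6**
Reactants: 5 (4S)-4-{[4-(tert-butyldimethylsilyloxy)-3-methoxyphenyl]methyl}oxolan-2-one; 7 3,4-bis(tert-butyldimethylsilyloxy)-5-methoxybenzaldehyde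
Product: 10 (3Z,4S)-3-{[3,4-bis(tert-butyldimethylsilyloxy)-5-methoxyphenyl]methylidene}-4-{[4-(tert-butyldimethylsilyloxy)-3-methoxyphenyl]methyl}oxolan-2-one, via enol phosphate 8 (not isolated), via phosphono lactone 9 (not isolated)
Conditions: LDA (1.05 equiv), THF, −78 °C; (PhO)2P(O)Cl (1.05 equiv); LDA (1.1 equiv), −78 → −20 °C; DMPU, then 7, −78 → 0 °C
Reagents that add atoms: none
Why: Proposed new method: one-flask O-phosphorylation of the lactone enolate, base-induced 1,3-O→C phosphoryl shift to the lithiated α-(diphenoxyphosphoryl) lactone and Horner–Wadsworth–Emmons olefination, in which the electron-poor diaryl phosphonate makes addition irreversible and oxaphosphetane collapse fast, so the kinetic adduct (aryl turned away from the C4 side chain, toward the flat lactone carbonyl) gives by syn-elimination the Z-alkene with aryl cis to C=O while the non-acidic C4–H keeps its S configuration; the closest known reactions are the vinyl phosphate → phosphonate rearrangement of lactone enol diethyl phosphates and the Ando-type Z-selective Horner–Wadsworth–Emmons reaction of acyclic α-substituted diaryl phosphonoacetates, and to my knowledge the two have not been combined on a diaryl phosphate of a β-substituted butyrolactone.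

**Step 7**
Reactants: 10 (3Z,4S)-3-{[3,4-bis(tert-butyldimethylsilyloxy)-5-methoxyphenyl]methylidene}-4-{[4-(tert-butyldimethylsilyloxy)-3-methoxyphenyl]methyl}oxolan-2-one
Product: 11 (3Z,4S)-3-[(3,4-dihydroxy-5-methoxyphenyl)methylidene]-4-[(4-hydroxy-3-methoxyphenyl)methyl]oxolan-2-one
Conditions: TBAF, AcOH (1:1), THF, 0 °C, argon, amber glass
Reagents that add atoms: none
Why: Acetic acid-buffered fluoride cleaves the three aryl Si–O bonds (desilylation) without forming free phenoxide, which avoids base-induced Z→E isomerisation through the push–pull quinone-methide form and air oxidation of the catechol, and leaves the lactone and C4 untouched.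

**Compound list**
1 | eugenol (4-allyl-2-methoxyphenol) | C=CCc1ccc(O)c(OC)c1 | starting material
2 | tert-butyl(4-allyl-2-methoxyphenoxy)dimethylsilane | C=CCc1ccc(O[Si](C)(C)C(C)(C)C)c(OC)c1 | intermediate
3 | rac-2,2-dichloro-3-{[4-(tert-butyldimethylsilyloxy)-3-methoxyphenyl]methyl}cyclobutan-1-one | COc1cc(CC2CC(=O)C2(Cl)Cl)ccc1O[Si](C)(C)C(C)(C)C | intermediate
4 | 3-{[4-(tert-butyldimethylsilyloxy)-3-methoxyphenyl]methyl}cyclobutan-1-one | COc1cc(CC2CC(=O)C2)ccc1O[Si](C)(C)C(C)(C)C | intermediate
5 | (4S)-4-{[4-(tert-butyldimethylsilyloxy)-3-methoxyphenyl]methyl}oxolan-2-one | COc1cc(C[C@@H]2COC(=O)C2)ccc1O[Si](C)(C)C(C)(C)C | intermediate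
6 | 5-hydroxyvanillin (3,4-dihydroxy-5-methoxybenzaldehyde) | COc1cc(C=O)cc(O)c1O | starting material
7 | 3,4-bis(tert-butyldimethylsilyloxy)-5-methoxybenzaldehyde | COc1cc(C=O)cc(O[Si](C)(C)C(C)(C)C)c1O[Si](C)(C)C(C)(C)C | intermediate
8 | diphenyl (4S)-4-{[4-(tert-butyldimethylsilyloxy)-3-methoxyphenyl]methyl}-4,5-dihydrofuran-2-yl phosphate (enol phosphate) | COc1cc(C[C@@H]2COC(OP(=O)(Oc3ccccc3)Oc3ccccc3)=C2)ccc1O[Si](C)(C)C(C)(C)C | intermediate
9 | diphenyl [(4R)-4-{[4-(tert-butyldimethylsilyloxy)-3-methoxyphenyl]methyl}-2-oxooxolan-3-yl]phosphonate, C3 epimers, present as its lithium enolate (4R only because P raises the CIP rank of C3; same arrangement in space as in 5) | COc1cc(C[C@@H]2COC(=O)C2P(=O)(Oc3ccccc3)Oc3ccccc3)ccc1O[Si](C)(C)C(C)(C)C | intermediate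
10 | (3Z,4S)-3-{[3,4-bis(tert-butyldimethylsilyloxy)-5-methoxyphenyl]methylidene}-4-{[4-(tert-butyldimethylsilyloxy)-3-methoxyphenyl]methyl}oxolan-2-one | COc1cc(C[C@@H]2COC(=O)/C2=C\c2cc(O[Si](C)(C)C(C)(C)C)c(O[Si](C)(C)C(C)(C)C)c(OC)c2)ccc1O[Si](C)(C)C(C)(C)C | intermediate
11 | (3Z,4S)-3-[(3,4-dihydroxy-5-methoxyphenyl)methylidene]-4-[(4-hydroxy-3-methoxyphenyl)methyl]oxolan-2-one | COc1cc(C[C@@H]2COC(=O)/C2=C\c2cc(O)c(O)c(OC)c2)ccc1O | target

**Step count and risks**
Total steps: 7. Longest linear sequence: 6 (steps 1, 2, 3, 4, 6, 7 from eugenol); step 5 is a one-step branch.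

Most likely to fail, first: step 6 (the proposed new step). The amide base may attack the electrophilic diaryl phosphate at phosphorus, the 1,3-shift may stall, and the lithium counter-ion may erode Z-selectivity. The fallback uses known chemistry, sets out from 5 (with 7) and comes back at 10. LiHMDS aldol addition of 5 to 7 (THF, −78 °C) gives the β-hydroxy lactone F1 as a mixture of epimers at C3 and the carbinol carbon. Mesylation (MsCl, Et3N) gives the mesylate F2, and DBU elimination gives the thermodynamic (3E,4S)-alkene F3. Irradiation at 350 nm in degassed solvent then gives a Z-enriched photostationary mixture, from which 10 is separated and the E isomer recycled.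

Second: step 4. The CH2 spacer between the ring and the arene weakens the differentiation of the two migrating bonds, so the ee may be only moderate. The fallback sets out from 4 and comes back at 5. Enantioselective deprotonation with a chiral lithium bis(1-phenylethyl)amide of the appropriate configuration, with Et3SiCl present (THF, −100 °C), gives the (S)-silyl enol ether F4. Ozonolysis with NaBH4 work-up gives the (S)-hydroxy acid F5, which closes to 5 on acidification.

Third: step 7. The Z-arylidene with a para-oxygenated ring can drift to E, and the free catechol is air-sensitive. The fallback sets out from 5 (with 7) and comes back at 11, and sets the geometry after the phenols are freed. The (3E,4S)-alkene F3, made as described above, is desilylated (TBAF/AcOH) to the (3E,4S)-triol F6. F6 is photoisomerised at 350 nm in degassed MeCN as the last operation, and 11 is separated from remaining E isomer.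

**Further compounds**
F1 | step 6 | (4S)-3-{[3,4-bis(tert-butyldimethylsilyloxy)-5-methoxyphenyl](hydroxy)methyl}-4-{[4-(tert-butyldimethylsilyloxy)-3-methoxyphenyl]methyl}oxolan-2-one, epimers at C3 and carbinol carbon | COc1cc(C[C@@H]2COC(=O)C2C(O)c2cc(O[Si](C)(C)C(C)(C)C)c(O[Si](C)(C)C(C)(C)C)c(OC)c2)ccc1O[Si](C)(C)C(C)(C)C
F2 | step 6 | methanesulfonate of F1 | COc1cc(C[C@@H]2COC(=O)C2C(OS(C)(=O)=O)c2cc(O[Si](C)(C)C(C)(C)C)c(O[Si](C)(C)C(C)(C)C)c(OC)c2)ccc1O[Si](C)(C)C(C)(C)C
F3 | step 6 | (3E,4S)-3-{[3,4-bis(tert-butyldimethylsilyloxy)-5-methoxyphenyl]methylidene}-4-{[4-(tert-butyldimethylsilyloxy)-3-methoxyphenyl]methyl}oxolan-2-one | COc1cc(C[C@@H]2COC(=O)/C2=C/c2cc(O[Si](C)(C)C(C)(C)C)c(O[Si](C)(C)C(C)(C)C)c(OC)c2)ccc1O[Si](C)(C)C(C)(C)C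
F4 | step 4 | (S)-tert-butyl[2-methoxy-4-({3-[(triethylsilyl)oxy]cyclobut-2-en-1-yl}methyl)phenoxy]dimethylsilane | COc1cc(C[C@@H]2C=C(O[Si](CC)(CC)CC)C2)ccc1O[Si](C)(C)C(C)(C)C
F5 | step 4 | (3S)-4-[4-(tert-butyldimethylsilyloxy)-3-methoxyphenyl]-3-(hydroxymethyl)butanoic acid | COc1cc(C[C@@H](CC(=O)O)CO)ccc1O[Si](C)(C)C(C)(C)C
F6 | step 7 | (3E,4S)-3-[(3,4-dihydroxy-5-methoxyphenyl)methylidene]-4-[(4-hydroxy-3-methoxyphenyl)methyl]oxolan-2-one | COc1cc(C[C@@H]2COC(=O)/C2=C/c2cc(O)c(O)c(OC)c2)ccc1O
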